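The readings are calculated with constants of no real substance; scatter was added.

A one-step picture, G to E, has no J in it, yet both runs below show J growing beside E. Our next run must therefore be charged for a ratio, E to J, and not for one yield.

| setting | elm | alder | flask |
|---|---|---|---|
| G | 0.40 M | 0.40 M | 0.40 M |
| D | 1 mol% | 2 mol% | 1 mol% |
| remark | the very flask that is asked about, followed so far | run made earlier |  |
| time |  |  | 6.0 h |

elm run (percent of the G charged)

| time / min | E / % | J / % |
|---|---|---|
| 1.50 | 4.7 | 1.1 |
| 4.00 | 9.1 | 0 |
| 8.00 | 15.2 | 0.9 |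
| 12.0 | 18.5 | 2.1 |
| 20.0 | 20.0 | 2.0 |
| 25.0 | 16.4 | 4.8 |
| 30.0 | 16.5 | 5.8 |

alder run (percent of the G charged)

| time / h | E / % | J / % |
|---|---|---|
| 0.500 | 15.8 | 5.3 |
| 0.667 | 17.5 | 7.2 |
| 1.00 | 15.5 | 9.4 |
| 1.50 | 14.4 | 12.3 |
| 2.50 | 15.0 | 15.2 |
| 4.00 | 14.5 | 16.0 |
| 6.00 | 14.4 | 17.4 |

(readings scatter by 1 percentage point)

- ratio of E to J at 15 s
- ratio of E to J at 10 min
- ratio of E to J at 6.0 h

- on the list of suspects stand: G <-> L; E <-> J; Z + D <-> G + D; J + D <-> Z + D; G <-> E

1. The decision is whether to double D in the elm recipe or leave it as charged.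

2. At the same moment, 30.0 min in elm and 0.500 h in alder, E reads 16.5% against 15.8% and J reads 5.8% against 5.3%. Elm has half the D of alder, yet the gaps of 0.7 percentage points and 0.5 points stay below the scatter of 1 point.

3. Late in alder, E barely moves, from 14.5% to 14.4%, and J steps from 16.0% to 17.4%. We take both as frozen, which is an assumption and not a finding, since J still steps by 1.4 points. The resting ratio, meaning E over J once both have stopped moving and read here from the sums of the last two alder readings, is 0.865. It is a reading, and if it holds it marks thermodynamic control of E against J.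

4. We leave D at 1 mol% and expect the resting ratio at 6.0 h, since these readings give no ground for doubling D.

5. The forecast gives 500 at 15 s, 10 at 10 min and 0.87 at 6.0 h, the last “independent of D”. It reads the same alder plateau as we do, so it is no second witness.

The asked flask gives 583 at 15 s, 12.4 at 10 min and 0.928 at 6.0 h.

    G ⇌ L (K = 0.737, k = 0.0617 min⁻¹)
    E ⇌ J (K = 1.10, k = 0.0105 min⁻¹)
    Z + D ⇌ G + D, rate k3*[D]*[Z] forward; the back reaction follows from the equilibrium constant (k = 2.17 M⁻¹ min⁻¹)
    J + D ⇌ Z + D, rate k4*[D]*[J] forward; the back reaction follows from the equilibrium constant (K = 0.380, k = 7.56 M⁻¹ min⁻¹)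
    G ⇌ E (K = 0.430, k = 0.0394 min⁻¹)

In the asked flask the forward loss of E to J alone has a half-life of 1.1 h, short against the 6.0 h of the run, and the end ratio stands at 1.07 times the resting ratio as read in alder, with a run ten times as long making no real difference to that ratio. The neighbour flask with 0.6 mol% of D has an E to J ratio of 14.0 at 10 min against 12.4 in the asked flask, and ends at 0.939, which is 1.09 times the resting ratio as read in alder.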